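**Retrosynthetic overview**
1. The last operation is a global Lewis-acid deprotection of four aryl methyl ethers and one tert-butyl ester. The protected skeleton is cut in the side chain, between the last CH2 of the (CH2)3 spacer and the CH(CH3) carbon that carries the CH2O-caffeoyl arm.
2. This bond is made by a one-pot hydroboration and nickel/chiral-diamine enantioconvergent alkyl–alkyl Suzuki–Miyaura coupling. The partners are a pent-4-en-2-yl tetralin and the racemic 2-bromopropyl ester of 3,4-dimethoxycinnamic acid, so both halves are joined and the last stereocenter is set from a racemate.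
3. Enabling feature: that CH(CH3) carbon is an unactivated secondary carbon, which becomes a planar radical after loss of Br. Its CH2–O–C(=O) arm places the caffeate carbonyl oxygen so that Ni–C, CH2, O, C=O and the O→Ni contact close a six-membered chelate. The partner carbon ends an unbranched three-carbon chain, i.e. it is the terminus of a vinyl group.
4. The pentenyl chain comes from an isopropenyl group by CuH-catalysed asymmetric hydroboration, which sets the CH(CH3) center next to the ring, followed by Zweifel vinylation.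
5. Ring order: the cyclohexane ring with both ring stereocenters is bought as (R)-carvone, and a temporary 2-pyrone ring is fused to it. The benzene ring is formed last by inverse-demand Diels–Alder reaction with loss of CO2 and MeOH, which places the ester, both oxygens and the single aromatic H. The caffeate ring is purchased.

Key step: step 9

Assumption: the absolute sense of induction of the (R,R)-diamine (step 9) is taken by analogy with simpler substrates, and the antipode is used if the sense is the opposite one. In step 6 whichever enantiomer of DTBM-SEGPHOS delivers the drawn diastereomer is taken; both ligands are sold as both antipodes.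

**Step 1**
Reactants: 1 (R)-(–)-carvone
Product: 3 (2R,5R)-2-methyl-5-(prop-1-en-2-yl)cyclohexan-1-one (trans-dihydrocarvone), via lithium enolate 2 (not isolated)
Conditions: L-Selectride, THF, –78 °C; AcOH quench; then NaOMe (cat.), MeOH, rt; chromatography
Reagents that add atoms: none
Why: Conjugate (1,4-) hydride reduction of the enone by the hindered borohydride spares the isolated alkene, and base equilibration of the α-methyl ketone puts the new methyl-bearing center (R) in the diequatorial trans arrangement relative to the isopropenyl center that comes from the chiral pool.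

**Step 2**
Reactants: 3 trans-dihydrocarvone; 4 dimethyl 2-(methoxymethylidene)propanedioate
Product: 7 methyl (5S,8R)-8-methyl-2-oxo-5-(prop-1-en-2-yl)-5,6,7,8-tetrahydro-2H-chromene-3-carboxylate, via kinetic lithium enolate 5 (not isolated), via oxocyclohexylmethylidene malonate 6 (not isolated)
Conditions: LDA, THF, –78 °C; 4, –78 °C to rt; cold 10% aq HCl
Reagents that add atoms: none
Why: Kinetic enolate formation at the unsubstituted α-CH2, addition–elimination on the alkoxymethylidenemalonate and O-acylative ring closure (3-carbomethoxy-2-pyrone annulation of a ketone enolate) turn the carbonyl carbon next to the methyl-bearing center into the future oxygen-flanked ring-fusion carbon; no stereocenter is formed and the cold acidic quench guards the vinylogously acidic C8–H.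

**Step 3**
Reactants: 8 1,1,2,2-tetramethoxyethane
Product: 10 1,1,2-trimethoxyethene, via 1-chloro-1,2,2-trimethoxyethane 9 (not isolated)
Conditions: AcCl, ZnBr2 (cat.), neat, rt; volatiles removed; KOt-Bu, THF, 0 °C to rt; distillation
Reagents that add atoms: none
Why: Zinc(II)-catalysed acetal–acyl chloride exchange gives the α-chloro ether, and E2 dehydrochlorination by the bulky alkoxide (ketene acetal synthesis by dehydrohalogenation) gives the electron-rich alkene, which has no stereocenter.

**Step 4**
Reactants: 7 pyrone ester; 10 1,1,2-trimethoxyethene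
Product: 13 methyl (5R,8S)-3,4-dimethoxy-5-methyl-8-(prop-1-en-2-yl)-5,6,7,8-tetrahydronaphthalene-2-carboxylate, via bicyclic lactone cycloadduct 11 (not isolated), via trimethoxycyclohexadiene 12 (not isolated)
Conditions: 10 (excess), mesitylene, 140 °C, sealed tube
Reagents that add atoms: none
Why: Inverse-electron-demand Diels–Alder reaction of the electron-poor pyrone, retro-[4+2] loss of CO2 and elimination of methanol (catechol annulation) build the benzene ring; both orientations of the dienophile lead to the same 2,3-dimethoxybenzoate, and the transient stereocenters vanish on aromatisation while the two ring stereocenters are untouched.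

**Step 5**
Reactants: 13 methyl ester
Product: 14 tert-butyl (5R,8S)-3,4-dimethoxy-5-methyl-8-(prop-1-en-2-yl)-5,6,7,8-tetrahydronaphthalene-2-carboxylate
Conditions: LiOt-Bu (excess), THF, rt; H2O
Reagents that add atoms: lithium tert-butoxide, [Li+].CC(C)(C)[O-]
Why: Alkoxide transesterification of a methyl benzoate with excess lithium tert-butoxide installs an ester that resists the nucleophiles of steps 6 to 9 and ionises under the final Lewis acid, and the lithium alkoxide is too weak a base to remove the allylic-benzylic C8–H, so no stereocenter is affected.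

**Step 6**
Reactants: 14 isopropenyl tetralin
Product: 15 tert-butyl (5R,8S)-3,4-dimethoxy-5-methyl-8-[(2S)-1-(4,4,5,5-tetramethyl-1,3,2-dioxaborolan-2-yl)propan-2-yl]-5,6,7,8-tetrahydronaphthalene-2-carboxylate
Conditions: CuCl (5 mol %), DTBM-SEGPHOS (5.5 mol %, the enantiomer that furnishes the S side-chain center), KOt-Bu (10 mol %), HBpin, toluene, rt
Reagents that add atoms: pinacolborane, [H]B1OC(C)(C)C(C)(C)O1
Why: Copper hydride-catalysed anti-Markovnikov asymmetric hydroboration of an unactivated 1,1-disubstituted alkene: ligand-controlled hydrocupration tells the methyl group from the bulky tetralinyl group and sets the side-chain center as S, and σ-bond metathesis with pinacolborane frees the primary boronate.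

**Step 7**
Reactants: 15 primary boronate
Product: 18 tert-butyl (5R,8S)-3,4-dimethoxy-5-methyl-8-[(2S)-pent-4-en-2-yl]-5,6,7,8-tetrahydronaphthalene-2-carboxylate, via vinyl boronate complex 16 (not isolated), via beta-iodoalkyl boronate 17 (not isolated)
Conditions: vinylMgBr, THF/DMSO 1:1, 0 °C to rt; I2, THF, 0 °C; NaOMe, MeOH, 0 °C to rt
Reagents that add atoms: vinylmagnesium bromide, C=C[Mg]Br
Why: Zweifel olefination: iodonium formation on the vinyl boronate triggers a 1,2-metallate shift of the primary alkyl group, and methoxide-induced anti elimination of boron and iodine gives the terminal alkene, the β-stereocenter being a spectator.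

**Step 8**
Reactants: 19 (E)-3,4-dimethoxycinnamic acid; 20 rac-2-bromopropan-1-ol
Product: 21 rac-2-bromopropyl (2E)-3-(3,4-dimethoxyphenyl)prop-2-enoate
Conditions: DCC, DMAP (cat.), CH2Cl2, 0 °C to rt
Reagents that add atoms: none
Why: Steglich esterification acylates the primary alcohol under neutral conditions that leave the secondary bromide alone, and the racemic center needs no control because step 9 is stereoconvergent.

**Step 9**
Reactants: 18 pentenyl tetralin; 21 racemic bromo ester
Product: 24 tert-butyl (5R,8S)-8-[(2S,6R)-7-{[(2E)-3-(3,4-dimethoxyphenyl)prop-2-enoyl]oxy}-6-methylheptan-2-yl]-3,4-dimethoxy-5-methyl-5,6,7,8-tetrahydronaphthalene-2-carboxylate, via B-alkyl-9-BBN 22 (not isolated), via potassium hexyloxyborate 23 (not isolated)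
Conditions: 9-BBN-H dimer, i-Pr2O, 60 °C; KOt-Bu and n-hexanol (each slightly less than 1 equiv per boron), rt; NiBr2·diglyme (10 mol %), (R,R)-N,N'-dimethyl-1,2-diphenylethane-1,2-diamine (12 mol %), 21, i-Pr2O, rt
Reagents that add atoms: none
Why: Proposed new method: anti-Markovnikov hydroboration of the vinyl group gives 22, its hexyloxyborate 23 transmetalates to diamine-ligated nickel, the alkylnickel(I) abstracts bromine from either enantiomer of 21 to give one planar secondary radical, and capture of this radical by alkylnickel(II) followed by C(sp3)–C(sp3) reductive elimination from nickel(III) forms the bond, so that both enantiomers of 21 are funnelled into one configuration. The closest known reaction type is the nickel/chiral 1,2-diamine enantioconvergent alkyl–alkyl Suzuki–Miyaura coupling of racemic O-carbamoyl bromohydrins with B-alkyl-9-BBN reagents at room temperature; new here is that an aryl-conjugated enoate ester takes the role of the directing carbamate. The step closes no ring. Its one new stereocenter, the CH(CH3) carbon next to the CH2O group, is set as R by the chiral diamine, which tells CH3 from the CH2O–C(=O) arm because the carbonyl oxygen binds nickel in a six-membered chelate, while the nearest stereocenter of 22 lies three bonds from boron and should not interfere. The selectivities needed are C–Br activation in preference to attack on the enoate and the two esters, and high facial discrimination at nickel. They are secured by the donor-substituted β-aryl enoate (a poor acceptor for nucleophilic alkyl radicals and alkylnickel species, yet a stronger Lewis base at oxygen than a plain alkanoate), by keeping alkoxide substoichiometric to boron so that it is bound as borate and cannot transesterify, and by the fact that a 1,2-acyloxy shift of the secondary radical would run uphill to a primary radical.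

**Step 10**
Reactants: 24 protected coupling product
Product: 25 (5R,8S)-8-[(2S,6R)-7-{[(2E)-3-(3,4-dihydroxyphenyl)prop-2-enoyl]oxy}-6-methylheptan-2-yl]-3,4-dihydroxy-5-methyl-5,6,7,8-tetrahydronaphthalene-2-carboxylic acid (CNP0492979.1)
Conditions: BBr3 (excess), CH2Cl2, –78 °C to 0 °C; ice/H2O
Reagents that add atoms: none
Why: Boron tribromide ether cleavage (bromide attack on the activated O–CH3 groups) and ionisation of the tert-butyl ester free both catechols and the acid, whereas the primary β-branched alkyl cinnamate offers neither an easy SN2 nor an SN1 path, and no stereocenter is touched.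

**Compound list**
1 | (R)-(–)-carvone | C=C(C)[C@@H]1CC=C(C)C(=O)C1 | starting material
2 | lithium (5R)-2-methyl-5-(prop-1-en-2-yl)cyclohex-1-en-1-olate | C=C(C)[C@@H]1CCC(C)=C([O-])C1.[Li+] | intermediate
3 | (2R,5R)-2-methyl-5-(prop-1-en-2-yl)cyclohexan-1-one | C=C(C)[C@@H]1CC[C@@H](C)C(=O)C1 | intermediate
4 | dimethyl 2-(methoxymethylidene)propanedioate | COC=C(C(=O)OC)C(=O)OC | starting material
5 | lithium (3R,6R)-6-methyl-3-(prop-1-en-2-yl)cyclohex-1-en-1-olate | C=C(C)[C@@H]1CC[C@@H](C)C([O-])=C1.[Li+] | intermediate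
6 | dimethyl 2-{[(3R,6R)-3-methyl-2-oxo-6-(prop-1-en-2-yl)cyclohexyl]methylidene}propanedioate (C1 epimers) | C=C(C)[C@@H]1CC[C@@H](C)C(=O)C1C=C(C(=O)OC)C(=O)OC | intermediate
7 | methyl (5S,8R)-8-methyl-2-oxo-5-(prop-1-en-2-yl)-5,6,7,8-tetrahydro-2H-chromene-3-carboxylate | C=C(C)[C@@H]1CC[C@@H](C)C2=C1C=C(C(=O)OC)C(=O)O2 | intermediate
8 | 1,1,2,2-tetramethoxyethane | COC(OC)C(OC)OC | starting material
9 | 1-chloro-1,2,2-trimethoxyethane (racemic) | COC(Cl)C(OC)OC | intermediate
10 | 1,1,2-trimethoxyethene | COC=C(OC)OC | intermediate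
11 | 2-oxabicyclo[2.2.2]oct-5-en-3-one cycloadduct of 7 and 10 (isomer mixture at the new centers) | C=C(C)[C@@H]1CC[C@@H](C)C23OC(=O)C(C(=O)OC)(C=C12)C(OC)(OC)C3OC | intermediate
12 | methyl (5R,8S)-3,3,4-trimethoxy-5-methyl-8-(prop-1-en-2-yl)-3,4,5,6,7,8-hexahydronaphthalene-2-carboxylate (C4 epimers) | C=C(C)[C@@H]1CC[C@@H](C)C2=C1C=C(C(=O)OC)C(OC)(OC)C2OC | intermediate
13 | methyl (5R,8S)-3,4-dimethoxy-5-methyl-8-(prop-1-en-2-yl)-5,6,7,8-tetrahydronaphthalene-2-carboxylate | C=C(C)[C@@H]1CC[C@@H](C)c2c1cc(C(=O)OC)c(OC)c2OC | intermediate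
14 | tert-butyl (5R,8S)-3,4-dimethoxy-5-methyl-8-(prop-1-en-2-yl)-5,6,7,8-tetrahydronaphthalene-2-carboxylate | C=C(C)[C@@H]1CC[C@@H](C)c2c1cc(C(=O)OC(C)(C)C)c(OC)c2OC | intermediate
15 | tert-butyl (5R,8S)-3,4-dimethoxy-5-methyl-8-[(2S)-1-(pinacolboryl)propan-2-yl]-5,6,7,8-tetrahydronaphthalene-2-carboxylate | CC1(C)OB(C[C@H](C)[C@@H]2CC[C@@H](C)c3c2cc(C(=O)OC(C)(C)C)c(OC)c3OC)OC1(C)C | intermediate
16 | bromomagnesium vinyl(alkyl)pinacolatoborate derived from 15 | C=C[B-]1(C[C@H](C)[C@@H]2CC[C@@H](C)c3c2cc(C(=O)OC(C)(C)C)c(OC)c3OC)OC(C)(C)C(C)(C)O1.[Mg+]Br | intermediate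
17 | 1-iodo-2-(pinacolboryl)pentan-4-yl tetralin (epimers at the boron-bearing carbon) | CC1(C)OB(C(CI)C[C@H](C)[C@@H]2CC[C@@H](C)c3c2cc(C(=O)OC(C)(C)C)c(OC)c3OC)OC1(C)C | intermediate
18 | tert-butyl (5R,8S)-3,4-dimethoxy-5-methyl-8-[(2S)-pent-4-en-2-yl]-5,6,7,8-tetrahydronaphthalene-2-carboxylate | C=CC[C@H](C)[C@@H]1CC[C@@H](C)c2c1cc(C(=O)OC(C)(C)C)c(OC)c2OC | intermediate
19 | (E)-3,4-dimethoxycinnamic acid | COc1ccc(/C=C/C(=O)O)cc1OC | starting material
20 | rac-2-bromopropan-1-ol | CC(Br)CO | starting material
21 | rac-2-bromopropyl (2E)-3-(3,4-dimethoxyphenyl)prop-2-enoate | CC(Br)COC(=O)/C=C/c1ccc(OC)c(OC)c1 | intermediate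
22 | B-alkyl-9-borabicyclo[3.3.1]nonane derived from 18 | B1(CCC[C@H](C)[C@@H]2CC[C@@H](C)c3c2cc(C(=O)OC(C)(C)C)c(OC)c3OC)C2CCCC1CCC2 | intermediate
23 | potassium B-alkyl-B-hexyloxy-9-boratabicyclo[3.3.1]nonane derived from 22 | CCCCCCO[B-]1(CCC[C@H](C)[C@@H]2CC[C@@H](C)c3c2cc(C(=O)OC(C)(C)C)c(OC)c3OC)C2CCCC1CCC2.[K+] | intermediate
24 | tert-butyl (5R,8S)-8-[(2S,6R)-7-{[(2E)-3-(3,4-dimethoxyphenyl)prop-2-enoyl]oxy}-6-methylheptan-2-yl]-3,4-dimethoxy-5-methyl-5,6,7,8-tetrahydronaphthalene-2-carboxylate | C[C@H](CCC[C@H](C)[C@@H]1CC[C@@H](C)c2c1cc(C(=O)OC(C)(C)C)c(OC)c2OC)COC(=O)/C=C/c1ccc(OC)c(OC)c1 | intermediate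
25 | CNP0492979.1 | C[C@H](CCC[C@H](C)[C@@H]1CC[C@@H](C)c2c1cc(C(=O)O)c(O)c2O)COC(=O)/C=C/c1ccc(O)c(O)c1 | target

**Totals.** Total step count: 10. Longest linear sequence: 8 (steps 1, 2, 4, 5, 6, 7, 9, 10).

**Three steps most likely to fail**

Step 9 (labelled).
- What may go wrong: weak binding of the ester oxygen to nickel may give poor facial discrimination at the new center. Alkoxide-mediated ester exchange, radical addition to the enoate or β-hydride elimination may erode the coupling.
- The fallback uses known chemistry. It makes the same bond by a 1,2-metallate shift under reagent control, sets out from 18 and comes back at 24.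
- Iridium-catalysed hydroboration of 18 with pinacolborane ([Ir(cod)Cl]2, dppe, CH2Cl2, rt) gives the primary pinacol boronate F1.
- Ethyl N,N-diisopropylcarbamate is lithiated with s-BuLi/(–)-sparteine (Et2O, –78 °C), F1 is added, and the boronate complex is warmed with MgBr2·OEt2. This moves the chain from boron to carbon with inversion at the carbenoid carbon and gives the secondary (R)-boronate F2.
- Matteson homologation (BrCH2Cl, n-BuLi, THF, –78 °C to rt) gives the homologated boronate F3.
- Oxidation (NaBO3·4H2O, THF/H2O) gives the primary alcohol F4.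
- Steglich esterification of F4 with 19 (DCC, DMAP) gives 24.

Step 6.
- What may go wrong: facial selectivity of the hydrocupration may be poor if the substrate bias opposes the ligand. Insertion of the hindered alkene may also be slow, which lets uncatalysed hydroboration compete.
- The fallback sets the same center by asymmetric conjugate reduction. It sets out from 14 and comes back at 18.
- Lemieux–Johnson cleavage (OsO4 cat., NaIO4, 2,6-lutidine, dioxane/H2O) gives the methyl ketone F5.
- Horner–Wadsworth–Emmons olefination (triethyl phosphonoacetate, NaH, THF) gives the (E)-enoate F6 after removal of the Z isomer.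
- Copper hydride-catalysed asymmetric conjugate reduction (CuCl, NaOt-Bu, p-tol-BINAP antipode chosen for S, PMHS, toluene) gives the saturated ethyl ester F7.
- DIBAL-H (CH2Cl2, –78 °C) reduces the unhindered alkyl ester only and gives the aldehyde F8.
- Wittig methylenation (Ph3P=CH2, THF) gives 18.

Step 10.
- What may go wrong: the caffeate ester may be lost under the large excess of Lewis acid, the hindered ether next to the benzylic methyl group may be cleaved incompletely, and the electron-rich rings may be tert-butylated.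
- The fallback moves the harsh demethylation to a stage without the caffeate and ends with a mild non-reductive debenzylation. It sets out from 18 and comes back at 25.
- BBr3 (CH2Cl2, –78 °C to 0 °C) on 18 gives the dihydroxy acid F9.
- BnBr, K2CO3, DMF gives the tribenzyl compound F10.
- Commercial (E)-3,4-bis(benzyloxy)cinnamic acid and 20 (DCC, DMAP) give the racemic bromo ester F11.
- F10 and F11 are joined under the conditions of step 9 to give the pentabenzyl coupling product F12.
- BCl3 with pentamethylbenzene as cation scavenger (CH2Cl2, –78 °C) removes all benzyl groups and gives 25.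

**Further compounds**
F1 | step 9 | tert-butyl (5R,8S)-3,4-dimethoxy-5-methyl-8-[(2S)-5-(pinacolboryl)pentan-2-yl]-5,6,7,8-tetrahydronaphthalene-2-carboxylate | CC1(C)OB(CCC[C@H](C)[C@@H]2CC[C@@H](C)c3c2cc(C(=O)OC(C)(C)C)c(OC)c3OC)OC1(C)C
F2 | step 9 | tert-butyl (5R,8S)-3,4-dimethoxy-5-methyl-8-[(2S,6R)-6-(pinacolboryl)heptan-2-yl]-5,6,7,8-tetrahydronaphthalene-2-carboxylate | C[C@H](CCC[C@H](C)[C@@H]1CC[C@@H](C)c2c1cc(C(=O)OC(C)(C)C)c(OC)c2OC)B1OC(C)(C)C(C)(C)O1
F3 | step 9 | tert-butyl (5R,8S)-3,4-dimethoxy-5-methyl-8-[(2S,6S)-6-methyl-7-(pinacolboryl)heptan-2-yl]-5,6,7,8-tetrahydronaphthalene-2-carboxylate | C[C@H](CCC[C@H](C)[C@@H]1CC[C@@H](C)c2c1cc(C(=O)OC(C)(C)C)c(OC)c2OC)CB1OC(C)(C)C(C)(C)O1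
F4 | step 9 | tert-butyl (5R,8S)-8-[(2S,6R)-7-hydroxy-6-methylheptan-2-yl]-3,4-dimethoxy-5-methyl-5,6,7,8-tetrahydronaphthalene-2-carboxylate | C[C@H](CCC[C@H](C)[C@@H]1CC[C@@H](C)c2c1cc(C(=O)OC(C)(C)C)c(OC)c2OC)CO
F5 | step 6 | tert-butyl (5R,8R)-8-acetyl-3,4-dimethoxy-5-methyl-5,6,7,8-tetrahydronaphthalene-2-carboxylate | CC(=O)[C@@H]1CC[C@@H](C)c2c1cc(C(=O)OC(C)(C)C)c(OC)c2OC
F6 | step 6 | tert-butyl (5R,8S)-8-[(2E)-4-ethoxy-4-oxobut-2-en-2-yl]-3,4-dimethoxy-5-methyl-5,6,7,8-tetrahydronaphthalene-2-carboxylate | CCOC(=O)/C=C(\C)[C@@H]1CC[C@@H](C)c2c1cc(C(=O)OC(C)(C)C)c(OC)c2OC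
F7 | step 6 | tert-butyl (5R,8S)-8-[(2S)-4-ethoxy-4-oxobutan-2-yl]-3,4-dimethoxy-5-methyl-5,6,7,8-tetrahydronaphthalene-2-carboxylate | CCOC(=O)C[C@H](C)[C@@H]1CC[C@@H](C)c2c1cc(C(=O)OC(C)(C)C)c(OC)c2OC
F8 | step 6 | tert-butyl (5R,8S)-3,4-dimethoxy-5-methyl-8-[(2S)-4-oxobutan-2-yl]-5,6,7,8-tetrahydronaphthalene-2-carboxylate | O=CC[C@H](C)[C@@H]1CC[C@@H](C)c2c1cc(C(=O)OC(C)(C)C)c(OC)c2OC
F9 | step 10 | (5R,8S)-3,4-dihydroxy-5-methyl-8-[(2S)-pent-4-en-2-yl]-5,6,7,8-tetrahydronaphthalene-2-carboxylic acid | C=CC[C@H](C)[C@@H]1CC[C@@H](C)c2c1cc(C(=O)O)c(O)c2O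
F10 | step 10 | benzyl (5R,8S)-3,4-bis(benzyloxy)-5-methyl-8-[(2S)-pent-4-en-2-yl]-5,6,7,8-tetrahydronaphthalene-2-carboxylate | C=CC[C@H](C)[C@@H]1CC[C@@H](C)c2c1cc(C(=O)OCc3ccccc3)c(OCc3ccccc3)c2OCc3ccccc3
F11 | step 10 | rac-2-bromopropyl (2E)-3-[3,4-bis(benzyloxy)phenyl]prop-2-enoate | CC(Br)COC(=O)/C=C/c1ccc(OCc2ccccc2)c(OCc2ccccc2)c1
F12 | step 10 | benzyl (5R,8S)-3,4-bis(benzyloxy)-8-[(2S,6R)-7-{[(2E)-3-[3,4-bis(benzyloxy)phenyl]prop-2-enoyl]oxy}-6-methylheptan-2-yl]-5-methyl-5,6,7,8-tetrahydronaphthalene-2-carboxylate | C[C@H](CCC[C@H](C)[C@@H]1CC[C@@H](C)c2c1cc(C(=O)OCc3ccccc3)c(OCc3ccccc3)c2OCc3ccccc3)COC(=O)/C=C/c1ccc(OCc2ccccc2)c(OCc2ccccc2)c1
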